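**Plan**

- Labels: ring A is the aromatic ring (the methylene bridge sits between two hydroxyl-bearing carbons, the third hydroxyl is para to the bridge, and butyryl is on one of the two remaining carbons). Ring B is the dienone, numbered B1 (bridge-bearing), B2 (C–OH), B3 (CMe2), B4 (C–OH), B5 (propionyl-bearing), B6 (C=O).
- Retrosynthesis: cut the bond from ring A to the butyryl carbonyl (Friedel–Crafts), then the bond from B5 to the propionyl carbonyl (enol ester to C-acyl shift). Ring B is then cut at B4–B5 and B6–B1, with B3–B4 opened and re-closed, into a 4,4-dimethylcyclobutenone and ethoxyacetylene. The four-membered ring is cut into a silyl ynol ether and dimethylketene.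
- Forward: ring A is bought as 1,3,5-tris(benzyloxy)benzene and extended to ArCH2–C≡C–OSi(i-Pr)3. A ketene [2+2] gives the cyclobutenone, and strain release then builds ring B. Propionyl goes onto ring B while ring A is benzylated; butyryl goes onto ring A once ring B has no free carbon.
- Enabling feature: B3 is quaternary (gem-dimethyl), so the annulation cannot aromatize and must end at the 6,6-dimethylcyclohexa-2,4-dienone. Oxygen is already on B2, B4 and B6 (siloxy, ketene carbonyl, ethoxy).
- Stereochemistry: the target has no stereocentre and no stereogenic double bond, so nothing has to be set.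

Key step: step 5

Remark: ring B of each enolized tri- or tetraketone is written in the tautomer of the target SMILES; these tautomers interconvert and are treated as one compound.

**Route**

Step 1
Reactants: 1 1,3,5-tris(benzyloxy)benzene; 2 ethyl chlorooxoacetate
Product: 3 ethyl 2-oxo-2-[2,4,6-tris(benzyloxy)phenyl]acetate
Conditions: TiCl4, CH2Cl2, −78 to −40 °C
Reagents that add atoms: ethyl chlorooxoacetate (2), CCOC(=O)C(Cl)=O
Why: Friedel–Crafts acylation of a phloroglucinol triether, which should be nucleophilic enough to react at −78 °C where TiCl4 spares aryl benzyl ethers; the three ring positions are equivalent and the keto ester product is deactivated toward a second acylation.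

Step 2
Reactants: 3 ethyl 2-oxo-2-[2,4,6-tris(benzyloxy)phenyl]acetate
Product: 5 ethyl 2-[2,4,6-tris(benzyloxy)phenyl]acetate, via mandelate ester 4 (not isolated)
Conditions: Et3SiH, CF3CO2H, CH2Cl2, 0 °C to rt
Reagents that add atoms: none
Why: Ionic hydrogenation, in which the protonated aryl ketone takes hydride from Et3SiH to give the mandelate 4, which ionizes to a benzylic cation stabilized by three alkoxy groups and is reduced a second time, while the ester and the benzyl ethers should survive at 0 °C.

Step 3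
Reactants: 5 ethyl 2-[2,4,6-tris(benzyloxy)phenyl]acetate
Product: 8 triisopropyl({3-[2,4,6-tris(benzyloxy)phenyl]prop-1-yn-1-yl}oxy)silane, via dibromo enolate 6 (not isolated), via lithium ynolate 7 (not isolated)
Conditions: CH2Br2, lithium 2,2,6,6-tetramethylpiperidide, THF, −78 °C; LiN(SiMe3)2; n-BuLi, −78 °C to rt; i-Pr3SiCl, −78 °C to rt
Reagents that add atoms: dibromomethane, BrCBr; chlorotriisopropylsilane, CC(C)[Si](Cl)(C(C)C)C(C)C
Why: Kowalski ester homologation stopped at the ynolate stage, in which dibromomethyllithium adds to the ester, LiN(SiMe3)2 converts the adduct into the dibromo enolate 6, bromine–lithium exchange and warming trigger the carbenoid 1,2-shift to the ynolate 7, and the bulky silyl chloride reacts at oxygen to give the silyl ynol ether.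

Step 4
Reactants: 8 triisopropyl({3-[2,4,6-tris(benzyloxy)phenyl]prop-1-yn-1-yl}oxy)silane; 9 isobutyryl chloride
Product: 11 4,4-dimethyl-2-[(2,4,6-tris(benzyloxy)phenyl)methyl]-3-(triisopropylsilyloxy)cyclobut-2-en-1-one, via dimethylketene 10 (not isolated)
Conditions: Et3N, CH2Cl2, rt to 40 °C, slow addition of 9
Reagents that add atoms: isobutyryl chloride (9), CC(C)C(Cl)=O
Why: Ketene–ynol ether [2+2] cycloaddition, in which dimethylketene from dehydrochlorination of 9 is attacked at its carbonyl carbon by the nucleophilic alkyl-bearing alkyne carbon and closes between the CMe2 carbon (future B3) and the siloxy carbon (future B2), the usual regiochemistry leading to 3-siloxycyclobutenones.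

Step 5
Reactants: 11 4,4-dimethyl-2-[(2,4,6-tris(benzyloxy)phenyl)methyl]-3-(triisopropylsilyloxy)cyclobut-2-en-1-one; 12 ethoxyacetylene
Product: 16 3-ethoxy-6,6-dimethyl-4-[(2,4,6-tris(benzyloxy)phenyl)methyl]-5-(triisopropylsilyloxy)cyclohexa-2,4-dien-1-one, via vinylketene 13 (not isolated), via vinylcyclobutenone 14 (not isolated), via dienylketene 15 (not isolated)
Conditions: 12 (4 equiv), toluene, 80 °C, sealed tube
Reagents that add atoms: ethoxyacetylene (12), CCOC#C
Why: Heating should open 11 by four-electron conrotatory cleavage of the B3–B4 bond to the vinylketene 13, whose ketene carbon B4 is attacked by the unsubstituted carbon of ethoxyacetylene (B5) while the ketene α-carbon B1 bonds to the ethoxy-bearing carbon (B6), giving the 4-vinylcyclobutenone 14; a second four-electron opening cleaves the temporary B1–B4 bond to the dienylketene 15. The closest known reaction type is the Danheiser annulation of cyclobutenones with alkoxy- and siloxyalkynes, which normally ends in a phenol by enolization and should stop here at the cyclohexa-2,4-dienone because B3 carries no hydrogen. Ring B closes by a thermally allowed six-electron disrotatory electrocyclization of the dienylketene between B4 and the dimethyl-bearing terminus B3. No stereocentre is created in 16; the racemic centre of 14 is destroyed in the second opening, and a dienylketene of the wrong geometry can return to 14 and reopen. The selectivity needed is the orientation of the ketene–alkyne union, and the polarization of the ynol ether (nucleophilic at its CH carbon) places ethoxy on B6 next to B1, while 80 °C keeps ethoxyacetylene below its own retro-ene breakdown.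

Step 6
Reactants: 16 3-ethoxy-6,6-dimethyl-4-[(2,4,6-tris(benzyloxy)phenyl)methyl]-5-(triisopropylsilyloxy)cyclohexa-2,4-dien-1-one
Product: 18 3,5-dihydroxy-4,4-dimethyl-2-[(2,4,6-tris(benzyloxy)phenyl)methyl]cyclohexa-2,5-dien-1-one, via monoethyl ether 17 (not isolated)
Conditions: 2 M HCl, THF, 40 °C
Reagents that add atoms: water, O
Why: Acid hydrolysis of a silyl enol ether and of a vinylogous ethyl ester (C-protonation, water addition, loss of ethanol), both part of a vinylogous acid and far more labile than the aryl benzyl ethers, which also keep ring A from cyclizing onto ring B.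

Step 7
Reactants: 18 3,5-dihydroxy-4,4-dimethyl-2-[(2,4,6-tris(benzyloxy)phenyl)methyl]cyclohexa-2,5-dien-1-one; 19 propanoyl chloride
Product: 21 3,5-dihydroxy-4,4-dimethyl-2-propanoyl-6-[(2,4,6-tris(benzyloxy)phenyl)methyl]cyclohexa-2,5-dien-1-one, via enol propanoate 20 (not isolated)
Conditions: Et3N, CH2Cl2, 0 °C; then DMAP (cat.), rt to 40 °C
Reagents that add atoms: propanoyl chloride (19), CCC(Cl)=O
Why: O-acylation of the enolized 1,3-dione followed by DMAP-catalysed enol ester to C-acyl rearrangement (a 1,3-acyl shift through the acylpyridinium–enolate pair), which can end only at B5, the one unsubstituted carbon between two ring carbonyls, whichever enol oxygen is acylated first, and which leaves the benzylated ring A untouched under non-acidic conditions.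

Step 8
Reactants: 21 3,5-dihydroxy-4,4-dimethyl-2-propanoyl-6-[(2,4,6-tris(benzyloxy)phenyl)methyl]cyclohexa-2,5-dien-1-one
Product: 22 3,5-dihydroxy-4,4-dimethyl-2-propanoyl-6-[(2,4,6-trihydroxyphenyl)methyl]cyclohexa-2,5-dien-1-one
Conditions: H2 (1 atm), Pd/C, EtOAc–MeOH, rt
Reagents that add atoms: none
Why: Catalytic hydrogenolysis of the three aryl benzyl ethers, under which the enolized, chelated tetraketone and the methylene bridge should not be reduced at 1 atm and rt.

Step 9
Reactants: 22 3,5-dihydroxy-4,4-dimethyl-2-propanoyl-6-[(2,4,6-trihydroxyphenyl)methyl]cyclohexa-2,5-dien-1-one; 23 butanoyl chloride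
Product: 24 2-[(3-butanoyl-2,4,6-trihydroxyphenyl)methyl]-3,5-dihydroxy-4,4-dimethyl-6-propanoylcyclohexa-2,5-dien-1-one (CNP0330971.0)
Conditions: AlCl3, PhNO2–CH2Cl2, 0 °C to rt; then 1 M HCl
Reagents that add atoms: butanoyl chloride (23), CCCC(Cl)=O
Why: Friedel–Crafts C-acylation of the free phloroglucinol ring, whose two unsubstituted carbons are equivalent and whose first acyl group deactivates it toward a second, while ring B has no unsubstituted carbon left and any enol esters are cleaved in the acidic work-up.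

**Compound list**

1 | 1,3,5-tris(benzyloxy)benzene | c1ccc(COc2cc(OCc3ccccc3)cc(OCc3ccccc3)c2)cc1 | starting material
2 | ethyl chlorooxoacetate | CCOC(=O)C(Cl)=O | starting material
3 | ethyl 2-oxo-2-[2,4,6-tris(benzyloxy)phenyl]acetate | CCOC(=O)C(=O)c1c(OCc2ccccc2)cc(OCc2ccccc2)cc1OCc1ccccc1 | intermediate
4 | ethyl 2-hydroxy-2-[2,4,6-tris(benzyloxy)phenyl]acetate (racemic, not isolated) | CCOC(=O)C(O)c1c(OCc2ccccc2)cc(OCc2ccccc2)cc1OCc1ccccc1 | intermediate
5 | ethyl 2-[2,4,6-tris(benzyloxy)phenyl]acetate | CCOC(=O)Cc1c(OCc2ccccc2)cc(OCc2ccccc2)cc1OCc1ccccc1 | intermediate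
6 | lithium 1,1-dibromo-3-[2,4,6-tris(benzyloxy)phenyl]prop-1-en-2-olate (not isolated) | [Li+].[O-]C(Cc1c(OCc2ccccc2)cc(OCc2ccccc2)cc1OCc1ccccc1)=C(Br)Br | intermediate
7 | lithium 3-[2,4,6-tris(benzyloxy)phenyl]prop-1-yn-1-olate (not isolated) | [Li+].[O-]C#CCc1c(OCc2ccccc2)cc(OCc2ccccc2)cc1OCc1ccccc1 | intermediate
8 | triisopropyl({3-[2,4,6-tris(benzyloxy)phenyl]prop-1-yn-1-yl}oxy)silane | CC(C)[Si](OC#CCc1c(OCc2ccccc2)cc(OCc2ccccc2)cc1OCc1ccccc1)(C(C)C)C(C)C | intermediate
9 | isobutyryl chloride | CC(C)C(Cl)=O | starting material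
10 | dimethylketene (not isolated) | CC(C)=C=O | intermediate
11 | 4,4-dimethyl-2-[(2,4,6-tris(benzyloxy)phenyl)methyl]-3-(triisopropylsilyloxy)cyclobut-2-en-1-one | CC(C)[Si](OC1=C(Cc2c(OCc3ccccc3)cc(OCc3ccccc3)cc2OCc2ccccc2)C(=O)C1(C)C)(C(C)C)C(C)C | intermediate
12 | ethoxyacetylene | CCOC#C | starting material
13 | 4-methyl-3-(triisopropylsilyloxy)-2-[(2,4,6-tris(benzyloxy)phenyl)methyl]penta-1,3-dien-1-one (not isolated) | CC(C)=C(O[Si](C(C)C)(C(C)C)C(C)C)C(=C=O)Cc1c(OCc2ccccc2)cc(OCc2ccccc2)cc1OCc1ccccc1 | intermediate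
14 | 3-ethoxy-4-[2-methyl-1-(triisopropylsilyloxy)prop-1-en-1-yl]-4-[(2,4,6-tris(benzyloxy)phenyl)methyl]cyclobut-2-en-1-one (racemic, not isolated) | CCOC1=CC(=O)C1(Cc1c(OCc2ccccc2)cc(OCc2ccccc2)cc1OCc1ccccc1)C(O[Si](C(C)C)(C(C)C)C(C)C)=C(C)C | intermediate
15 | (3E)-3-ethoxy-6-methyl-5-(triisopropylsilyloxy)-4-[(2,4,6-tris(benzyloxy)phenyl)methyl]hepta-1,3,5-trien-1-one (not isolated) | O=C=C/C(OCC)=C(\C(O[Si](C(C)C)(C(C)C)C(C)C)=C(C)C)Cc1c(OCc2ccccc2)cc(OCc2ccccc2)cc1OCc1ccccc1 | intermediate
16 | 3-ethoxy-6,6-dimethyl-4-[(2,4,6-tris(benzyloxy)phenyl)methyl]-5-(triisopropylsilyloxy)cyclohexa-2,4-dien-1-one | CCOC1=CC(=O)C(C)(C)C(O[Si](C(C)C)(C(C)C)C(C)C)=C1Cc1c(OCc2ccccc2)cc(OCc2ccccc2)cc1OCc1ccccc1 | intermediate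
17 | 3-ethoxy-5-hydroxy-6,6-dimethyl-4-[(2,4,6-tris(benzyloxy)phenyl)methyl]cyclohexa-2,4-dien-1-one (not isolated) | CCOC1=CC(=O)C(C)(C)C(O)=C1Cc1c(OCc2ccccc2)cc(OCc2ccccc2)cc1OCc1ccccc1 | intermediate
18 | 3,5-dihydroxy-4,4-dimethyl-2-[(2,4,6-tris(benzyloxy)phenyl)methyl]cyclohexa-2,5-dien-1-one | CC1(C)C(O)=CC(=O)C(Cc2c(OCc3ccccc3)cc(OCc3ccccc3)cc2OCc2ccccc2)=C1O | intermediate
19 | propanoyl chloride | CCC(Cl)=O | starting material
20 | 5-hydroxy-6,6-dimethyl-3-oxo-4-[(2,4,6-tris(benzyloxy)phenyl)methyl]cyclohexa-1,4-dien-1-yl propanoate (not isolated) | CCC(=O)OC1=CC(=O)C(Cc2c(OCc3ccccc3)cc(OCc3ccccc3)cc2OCc2ccccc2)=C(O)C1(C)C | intermediate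
21 | 3,5-dihydroxy-4,4-dimethyl-2-propanoyl-6-[(2,4,6-tris(benzyloxy)phenyl)methyl]cyclohexa-2,5-dien-1-one | CCC(=O)C1=C(O)C(C)(C)C(O)=C(Cc2c(OCc3ccccc3)cc(OCc3ccccc3)cc2OCc2ccccc2)C1=O | intermediate
22 | 3,5-dihydroxy-4,4-dimethyl-2-propanoyl-6-[(2,4,6-trihydroxyphenyl)methyl]cyclohexa-2,5-dien-1-one | CCC(=O)C1=C(O)C(C)(C)C(O)=C(Cc2c(O)cc(O)cc2O)C1=O | intermediate
23 | butanoyl chloride | CCCC(Cl)=O | starting material
24 | 2-[(3-butanoyl-2,4,6-trihydroxyphenyl)methyl]-3,5-dihydroxy-4,4-dimethyl-6-propanoylcyclohexa-2,5-dien-1-one | CCCC(=O)c1c(O)cc(O)c(CC2=C(O)C(C)(C)C(O)=C(C(=O)CC)C2=O)c1O | target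

**Step count and risks**

Total step count: 9. Longest linear sequence: 9 steps (1 to 24).

Steps most likely to fail:

1. Step 5. The first ring opening of the fully substituted cyclobutenone may be slower than the retro-ene breakdown of ethoxyacetylene to ketene and ethylene, and the crowded vinylketene may be lost through a 1,5-hydrogen shift from a methyl group before it is trapped. The fallback takes ring B from the aromatic pool and sets out from 1. Vilsmeier–Haack formylation of 1 (POCl3, DMF, 0 °C to rt, then aqueous NaOAc) should give 2,4,6-tris(benzyloxy)benzaldehyde F1. Commercial 1-(2,4,6-trihydroxyphenyl)propan-1-one would be gem-dimethylated on the ring (MeI, NaOMe, MeOH) to 3,5-dihydroxy-4,4-dimethyl-2-propanoylcyclohexa-2,5-dien-1-one F2. Knoevenagel condensation of F2 with F1 (L-proline cat., CH2Cl2, rt) should give the benzylidene triketone F3, which diethyl 2,6-dimethyl-1,4-dihydropyridine-3,5-dicarboxylate (Hantzsch ester) present in the same flask should reduce by conjugate hydride transfer. This reductive alkylation comes back to the route at 21, before step 8.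

2. Step 3. The lithium amide or the carbenoid may deprotonate the acidic benzylic α-position of the arylacetate instead of adding to the carbonyl, and the benzyl ethers may undergo α-lithiation and 1,2-Wittig rearrangement while excess n-BuLi warms. The fallback sets out from 5 and reaches the ynolate by oxidation instead of rearrangement. Reduction with i-Bu2AlH (toluene, −78 °C) should give 2-[2,4,6-tris(benzyloxy)phenyl]acetaldehyde F4. Ohira–Bestmann homologation (dimethyl (1-diazo-2-oxopropyl)phosphonate, K2CO3, MeOH, 0 °C to rt) should give 1,3,5-tris(benzyloxy)-2-(prop-2-yn-1-yl)benzene F5. Deprotonation with LiN(SiMe3)2 (THF, −78 °C) gives the lithium acetylide F6, which lithium tert-butyl peroxide (−78 to 0 °C) should oxidize to the ynolate 7; i-Pr3SiOTf would then silylate 7 on oxygen. The fallback comes back to the route at 8.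

3. Step 9. The Lewis acid may fragment or scramble the methylene bridge, an ortho phenol of ring A may cyclodehydrate onto a ring-B carbonyl, and acyl groups may exchange between the rings. The fallback sets out from 22 and replaces the acylium electrophile by a nitrile. A Houben–Hoesch reaction with butyronitrile (ZnCl2, HCl gas, Et2O, 0 °C) should precipitate the ketiminium chloride F7, which cannot react a second time. Hydrolysis in water at 80 °C comes back to the route at 24.

**Further compounds**

F1 | step 5 | 2,4,6-tris(benzyloxy)benzaldehyde | O=Cc1c(OCc2ccccc2)cc(OCc2ccccc2)cc1OCc1ccccc1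
F2 | step 5 | 3,5-dihydroxy-4,4-dimethyl-2-propanoylcyclohexa-2,5-dien-1-one | CCC(=O)C1=C(O)C(C)(C)C(O)=CC1=O
F3 | step 5 | 3-hydroxy-4,4-dimethyl-2-propanoyl-6-{[2,4,6-tris(benzyloxy)phenyl]methylidene}cyclohex-2-ene-1,5-dione (alkene geometry not defined) | CCC(=O)C1=C(O)C(C)(C)C(=O)C(=Cc2c(OCc3ccccc3)cc(OCc3ccccc3)cc2OCc2ccccc2)C1=O
F4 | step 3 | 2-[2,4,6-tris(benzyloxy)phenyl]acetaldehyde | O=CCc1c(OCc2ccccc2)cc(OCc2ccccc2)cc1OCc1ccccc1
F5 | step 3 | 1,3,5-tris(benzyloxy)-2-(prop-2-yn-1-yl)benzene | C#CCc1c(OCc2ccccc2)cc(OCc2ccccc2)cc1OCc1ccccc1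
F6 | step 3 | lithium 3-[2,4,6-tris(benzyloxy)phenyl]prop-1-yn-1-ide | [Li]C#CCc1c(OCc2ccccc2)cc(OCc2ccccc2)cc1OCc1ccccc1
F7 | step 9 | 1-{3-[(2,4-dihydroxy-3,3-dimethyl-6-oxo-5-propanoylcyclohexa-1,4-dien-1-yl)methyl]-2,4,6-trihydroxyphenyl}butan-1-iminium chloride | CCCC(=[NH2+])c1c(O)cc(O)c(CC2=C(O)C(C)(C)C(O)=C(C(=O)CC)C2=O)c1O.[Cl-]
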